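**Plan**
- Retrosynthesis: the two C–Br bonds at C2 and C4 of phenol ring A are cut first (late electrophilic bromination) and the phenol is masked as its methyl ether, leading back to 2,4-dibromo-1-(2-methoxyphenoxy)benzene.
- Ring B is then cut at C1'–C2' and C5'–C6'. It carries the ether oxygen at C1', bromine at C2' and C4' and hydrogen at C3', C5' and C6', which is C3(Br)–C4(H)–C5(Br)–C6(H) of 3,5-dibromo-2-pyrone joined to the O–C≡C–H unit of an aryl ynol ether.
- The ynol ether is cut at its O–C(sp) bond to guaiacol and trichloroethylene; the pyrone comes from coumalic acid.
- Forward: pyrone (step 1) and ynol ether (steps 2–3) are made separately, ring B (the only ring built) arises in step 4 by [4+2] cycloaddition and loss of CO2, then demethylation (step 5) and dibromination of ring A (step 6).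
- Stereochemistry: the target has no stereogenic element; the only stereocentres on the way (bridgeheads of the cycloadduct) vanish in the same step.

Key step: step 4

Remark: because the target is achiral, the requirement of a single enantiomer is met without any asymmetric step.

**Route**

Step 1
Reactants: 1 coumalic acid (2-oxo-2H-pyran-5-carboxylic acid)
Product: 3 3,5-dibromo-2H-pyran-2-one, via 5-bromo-2-pyrone 2 (not isolated)
Conditions: NBS (2.5 equiv), LiOAc (cat.), MeCN–H2O, rt
Reagents that add atoms: N-bromosuccinimide, O=C1CCC(=O)N1Br
Why: A lithium-acetate-catalysed Hunsdiecker-type bromodecarboxylation should replace the C5 carboxyl group by bromine (Br+ attack on the enol-ether-like C5=C6 bond, then loss of CO2), after which the second equivalent of NBS brominates the now more electron-rich pyrone at C3 by electrophilic substitution, a one-pot sequence established for coumalic acid itself.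

Step 2
Reactants: 4 guaiacol (2-methoxyphenol); 5 trichloroethylene
Product: 7 1-{[(E)-1,2-dichloroethenyl]oxy}-2-methoxybenzene, via dichloroacetylene 6 (not isolated)
Conditions: K2CO3, DMF, 70 °C, closed flask under N2
Reagents that add atoms: none
Why: Carbonate should dehydrochlorinate trichloroethylene to dichloroacetylene, to which the phenoxide adds in anti fashion (nucleophilic vinylic substitution by elimination–addition), the standard entry to aryl (E)-1,2-dichlorovinyl ethers; the alkene geometry is of no consequence later.

Step 3
Reactants: 7 1-{[(E)-1,2-dichloroethenyl]oxy}-2-methoxybenzene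
Product: 10 1-(ethynyloxy)-2-methoxybenzene, via chloroalkynyl ether 8 (not isolated), via lithium acetylide 9 (not isolated)
Conditions: n-BuLi (2.2 equiv), THF, −78 to −40 °C; then H2O, −78 to 0 °C; cold work-up, solvent switched to toluene without taking to dryness
Reagents that add atoms: none
Why: Deprotonation of the vinyl C–H and β-elimination of chloride should give the chloroalkyne, chlorine–lithium exchange with the second equivalent the lithium acetylide, and protonation the terminal ynol ether (the standard dichlorovinyl ether route to ynol ethers), all faster at −78 °C than methoxy-directed ring lithiation.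

Step 4
Reactants: 3 3,5-dibromo-2H-pyran-2-one; 10 1-(ethynyloxy)-2-methoxybenzene
Product: 12 2,4-dibromo-1-(2-methoxyphenoxy)benzene, via bridged diene lactone 11 (not isolated)
Conditions: 10 (1.5 equiv, fresh toluene solution), BHT (cat.), toluene, sealed tube, 110 °C
Reagents that add atoms: none
Why: The electron-poor pyrone 3 should act as an inverse-electron-demand diene through C3–C6, the nucleophilic terminal carbon of ynol ether 10 bonding to the electrophilic C6 and the oxygen-bearing carbon to C3 in an asynchronous concerted [4+2] cycloaddition to give the bridged lactone 11, which aromatises under the same conditions by retro-[4+2] loss of CO2. The closest known reaction type is the Diels–Alder/decarboxylation benzannulation of 2-pyrones with alkynes, together with the inverse-demand cycloadditions of 3,5-dibromo-2-pyrone with enol ethers, which place the alkoxy carbon next to C3. Ring B, the only ring formed, closes by an intermolecular two-bond [4+2] annulation (C1'–C2' and C5'–C6'), four carbons coming from the pyrone and two from the alkyne. No stereocentre survives, since the two bridgehead centres of racemic 11 are lost with CO2, so endo/exo and facial selectivity are irrelevant. The step needs regioselectivity only, secured by matching the largest HOMO coefficient of the ynol ether (terminal carbon, β to oxygen) with the largest LUMO coefficient of the pyrone (C6); the wrong orientation would give a 3,5-dibromophenyl ether, and because both bromines arrive on pyrone carbons no halogenation or C–O coupling on ring B is needed.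

Step 5
Reactants: 12 2,4-dibromo-1-(2-methoxyphenoxy)benzene
Product: 14 2-(2,4-dibromophenoxy)phenol, via aryloxydibromoborane 13 (not isolated)
Conditions: BBr3 (2 equiv), CH2Cl2, −78 °C to rt; then H2O
Reagents that add atoms: none
Why: BBr3 should coordinate the more basic methyl ether oxygen and bromide cleave the O–CH3 bond by SN2 (Lewis-acid ether cleavage), whereas the diaryl ether offers no sp3 carbon and the aryl bromides are inert; hydrolysis of the aryloxyborane on work-up frees the phenol.

Step 6
Reactants: 14 2-(2,4-dibromophenoxy)phenol
Product: 16 2,4-dibromo-6-(2,4-dibromophenoxy)phenol, via para-monobromide 15 (not isolated)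
Conditions: Br2 (2.05 equiv), CH2Cl2, 0 °C to rt
Reagents that add atoms: bromine, BrBr
Why: Electrophilic aromatic bromination should be steered by the free hydroxyl, the strongest donor present, to its para and free ortho positions (C4 and C6 of 14, i.e. C4 and C2 of the target), since the sites ortho and para to the bridging oxygen are served only by a weaker donor shared with ring B, which is itself deactivated by two bromines.

**Compound list**
1 | coumalic acid (2-oxo-2H-pyran-5-carboxylic acid) | O=C(O)c1ccc(=O)oc1 | starting material
2 | 5-bromo-2H-pyran-2-one | O=c1ccc(Br)co1 | intermediate (not isolated)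
3 | 3,5-dibromo-2H-pyran-2-one | O=c1occ(Br)cc1Br | intermediate
4 | guaiacol (2-methoxyphenol) | COc1ccccc1O | starting material
5 | trichloroethylene | ClC=C(Cl)Cl | starting material
6 | dichloroacetylene | ClC#CCl | intermediate (not isolated)
7 | 1-{[(E)-1,2-dichloroethenyl]oxy}-2-methoxybenzene | COc1ccccc1O/C(Cl)=C\Cl | intermediate
8 | 1-[(chloroethynyl)oxy]-2-methoxybenzene | COc1ccccc1OC#CCl | intermediate (not isolated)
9 | [(2-methoxyphenoxy)ethynyl]lithium | [Li]C#COc1ccccc1OC | intermediate (not isolated)
10 | 1-(ethynyloxy)-2-methoxybenzene | C#COc1ccccc1OC | intermediate
11 | 4,7-dibromo-5-(2-methoxyphenoxy)-2-oxabicyclo[2.2.2]octa-5,7-dien-3-one (racemic; both bridgehead centres are lost with CO2) | O=C1OC2C=C(Oc3ccccc3OC)C1(Br)C=C2Br | intermediate (not isolated)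
12 | 2,4-dibromo-1-(2-methoxyphenoxy)benzene | COc1ccccc1Oc1ccc(Br)cc1Br | intermediate
13 | dibromo[2-(2,4-dibromophenoxy)phenoxy]borane | BrB(Br)Oc1ccccc1Oc1ccc(Br)cc1Br | intermediate (not isolated)
14 | 2-(2,4-dibromophenoxy)phenol | Oc1ccccc1Oc1ccc(Br)cc1Br | intermediate
15 | 4-bromo-2-(2,4-dibromophenoxy)phenol | Oc1ccc(Br)cc1Oc1ccc(Br)cc1Br | intermediate (not isolated)
16 | 2,4-dibromo-6-(2,4-dibromophenoxy)phenol | Oc1c(Br)cc(Br)cc1Oc1ccc(Br)cc1Br | target

**Totals**
Total step count: 6 (steps 1 and 2–3 converge at step 4).
Longest linear sequence: 5 steps (guaiacol → 7 → 10 → 12 → 14 → 16).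

**Steps most likely to fail**

1. Step 4. Thermal oligomerisation of the terminal ynol ether may outpace a sluggish cycloaddition, or the orientation of the addition may erode. Fallback: the diaryl ether C–O bond would be made instead by ligand coupling at iodine(III). Setting out from guaiacol 4, its sodium salt (aq. NaOH, dioxane, 80 °C) would be arylated with bis(2,4-dibromophenyl)iodonium chloride F1, itself to be prepared from 1,3-dibromobenzene and iodyl sulfate in sulfuric acid followed by chloride precipitation. This is the established way to polybrominated diphenyl ethers and comes back to the route at 12.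

2. Step 3. The terminal ynol ether may oligomerise during aqueous work-up and solvent exchange before it can be used. Fallback: setting out from 7, the same n-BuLi treatment would be ended by trapping the acetylide with Me3SiCl at −78 °C to give the storable silyl-capped ynol ether [(2-methoxyphenoxy)ethynyl]trimethylsilane F2. Heating F2 with pyrone 3 (xylene, 140 °C) should give, through the silylated bridged lactone F3 and loss of CO2, the silylated diaryl ether [3,5-dibromo-2-(2-methoxyphenoxy)phenyl]trimethylsilane F4. Here the oxygen-bearing alkyne carbon should again bond to C3, the developing positive charge being β to silicon. Acid protodesilylation (TFA, 40 °C; ipso attack ortho to the ether oxygen) then returns to the route at 12.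

3. Step 6. Site control may be imperfect in the one-pot double substitution: some attack para to the bridging oxygen, or a third bromine entering before both wanted sites are filled. Fallback: two separately controlled monobrominations that rely on different delivery mechanisms. Setting out from 14, Br2/t-BuNH2 (toluene, −70 °C to rt) should deliver bromine only ortho to the hydroxyl through the hydrogen-bonded N-bromoamine, giving 2-bromo-6-(2,4-dibromophenoxy)phenol F5. Tetrabutylammonium tribromide (CH2Cl2–MeOH, rt) should then fill the para position one equivalent at a time, arriving at 16.

Further compounds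
F1 | step 4 | bis(2,4-dibromophenyl)iodonium chloride | [Cl-].Brc1ccc([I+]c2ccc(Br)cc2Br)c(Br)c1
F2 | step 3 | [(2-methoxyphenoxy)ethynyl]trimethylsilane | COc1ccccc1OC#C[Si](C)(C)C
F3 | step 3 | 4,7-dibromo-5-(2-methoxyphenoxy)-6-(trimethylsilyl)-2-oxabicyclo[2.2.2]octa-5,7-dien-3-one | O=C1OC2C([Si](C)(C)C)=C(Oc3ccccc3OC)C1(Br)C=C2Br
F4 | step 3 | [3,5-dibromo-2-(2-methoxyphenoxy)phenyl]trimethylsilane | COc1ccccc1Oc1c(Br)cc(Br)cc1[Si](C)(C)C
F5 | step 6 | 2-bromo-6-(2,4-dibromophenoxy)phenol | Oc1c(Br)cccc1Oc1ccc(Br)cc1Br
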